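**Retrosynthetic overview**

- The 3β-angelate and 4β-acetate come from a Woodward cis-hydroxyacetoxylation of a C3=C4 alkene, itself made from the C4 ketone (enol triflate, methyl coupling); the 7α-hydroxyl comes from α-hydroxylation of the C8 dienolate.
- Feature used: the C4 and C8 carbonyls are 1,5-related through C5–C6–C7 of ring B, and C7 carries an isopropenyl group next to the C8 ketone. This is the pattern left when the extended dienolate of an isobutenyl ketone reacts at its α-carbon.
- Key disconnection C6–C7: the dienolate of the C8 isobutenyl ketone adds through C7 to C6 of an exocyclic enone (C5=C6, C4=O) on ring A, closing ring B and releasing the C11=C12 alkene.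
- The monocyclic precursor is built on quaternary C10: copper-catalysed asymmetric Me3Al addition to 3-allylcyclohexenone, regiospecific hydroxymethylation of the resulting enolate (C6), and allyl → aldehyde → isobutenyl ketone (C8, C7, C11–C13).
- Ring order: ring A is purchased (3-ethoxycyclohexenone); ring B is closed in the key step.

Key step: step 10

Numbering: eudesmane numbering is used throughout (ring A = C1–C5, C10; ring B = C5–C10; C14 = methyl on C10, C15 = methyl on C4, C11–C13 = isopropenyl on C7); β is the face of the C10 methyl.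
Assumption: the phosphoramidite enantiomer that gives the (R) quaternary centre in step 2 is used; its sense of induction is to be confirmed on the first run.

**Step 1**
Reactants: 1 3-ethoxycyclohex-2-en-1-one; 2 allylmagnesium bromide
Product: 4 3-allylcyclohex-2-en-1-one, via 1-allyl-3-ethoxycyclohex-2-en-1-ol 3 (not isolated)
Conditions: CH2=CHCH2MgBr, THF, 0 °C; then 1 M HCl (aq), 0 °C, short contact
Reagents that add atoms: water, O
Why: 1,2-addition of the Grignard reagent to the vinylogous ester and acid hydrolysis with allylic transposition (Stork–Danheiser-type sequence) is the standard entry to 3-substituted cyclohexenones; the brief, cold acid treatment should keep the skipped alkene out of conjugation.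

**Step 2**
Reactants: 4 3-allylcyclohex-2-en-1-one
Product: 6 (R)-3-allyl-3-methyl-1-(trimethylsilyloxy)cyclohex-1-ene, via dimethylaluminium enolate 5 (not isolated)
Conditions: Me3Al, copper thiophene-2-carboxylate Cu(O2CC4H3S) (2 mol %), O,O'-(1,1'-binaphthyl-2,2'-diyl) N,N-bis(1-phenylethyl)phosphoramidite (4 mol %), Et2O, −30 °C; then Me3SiCl, Et3N, THF, −30 °C → rt
Reagents that add atoms: trimethylaluminium, C[Al](C)C; chlorotrimethylsilane, C[Si](C)(C)Cl
Why: copper–phosphoramidite-catalysed asymmetric conjugate addition of Me3Al to a 3-substituted cyclohexenone builds the quaternary C10 centre with the catalyst choosing the enone face, and O-silylation of the aluminium enolate preserves the C4–C5 enolate regiochemistry.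

**Step 3**
Reactants: 6 (R)-3-allyl-3-methyl-1-(trimethylsilyloxy)cyclohex-1-ene
Product: 7 (3R)-3-allyl-2-(hydroxymethyl)-3-methylcyclohexan-1-one (both C2 epimers)
Conditions: aq. HCHO (37 %), Yb(OTf)3 (10 mol %), THF, rt
Reagents that add atoms: formaldehyde, C=O
Why: the lanthanide-triflate-catalysed Mukaiyama aldol reaction of a silyl enol ether with aqueous formaldehyde should attach C6 to C5 regiospecifically, even next to the quaternary carbon; the new C5 centre forms as a mixture that is erased in step 9.

**Step 4**
Reactants: 7 (3R)-3-allyl-2-(hydroxymethyl)-3-methylcyclohexan-1-one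
Product: 8 (3R)-3-allyl-2-[(tert-butyldimethylsilyloxy)methyl]-3-methylcyclohexan-1-one
Conditions: tBuMe2SiCl, imidazole, CH2Cl2, rt
Reagents that add atoms: tert-butyldimethylsilyl chloride, CC(C)(C)[Si](C)(C)Cl
Why: standard silylation of the primary alcohol blocks retro-aldol loss of formaldehyde and premature elimination during the Grignard step.

**Step 5**
Reactants: 8 (3R)-3-allyl-2-[(tert-butyldimethylsilyloxy)methyl]-3-methylcyclohexan-1-one
Product: 10 2-[(1R)-2-[(tert-butyldimethylsilyloxy)methyl]-1-methyl-3-oxocyclohexyl]acetaldehyde, via secondary ozonide 9 (not isolated)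
Conditions: O3, CH2Cl2, −78 °C; then PPh3, −78 °C → rt
Reagents that add atoms: ozone, [O-][O+]=O
Why: ozonolysis with reductive work-up cleaves the only alkene and turns the allyl group into the C9–C8 acetaldehyde arm without touching the ketone or the silyl ether.

**Step 6**
Reactants: 10 2-[(1R)-2-[(tert-butyldimethylsilyloxy)methyl]-1-methyl-3-oxocyclohexyl]acetaldehyde; 11 2-methylprop-1-enylmagnesium bromide
Product: 12 (3R)-2-[(tert-butyldimethylsilyloxy)methyl]-3-(2-hydroxy-4-methylpent-3-enyl)-3-methylcyclohexan-1-one (carbinol epimers)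
Conditions: Me2C=CHMgBr (1.1 equiv), THF, −78 °C; NH4Cl (aq)
Reagents that add atoms: none
Why: Grignard addition at −78 °C should select the aldehyde over the ring ketone, which is hindered by its α-branch and the adjacent quaternary carbon; the carbinol centre is removed in step 7.

**Step 7**
Reactants: 12 (3R)-2-[(tert-butyldimethylsilyloxy)methyl]-3-(2-hydroxy-4-methylpent-3-enyl)-3-methylcyclohexan-1-one
Product: 13 (3R)-2-[(tert-butyldimethylsilyloxy)methyl]-3-methyl-3-(4-methyl-2-oxopent-3-enyl)cyclohexan-1-one
Conditions: Dess–Martin periodinane, NaHCO3, CH2Cl2, 0 °C → rt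
Reagents that add atoms: none
Why: buffered Dess–Martin oxidation of the allylic alcohol gives the β,β-dimethyl enone under neutral conditions that leave the silyl ether and the C5 position alone.

**Step 8**
Reactants: 13 (3R)-2-[(tert-butyldimethylsilyloxy)methyl]-3-methyl-3-(4-methyl-2-oxopent-3-enyl)cyclohexan-1-one
Product: 14 (3R)-2-(hydroxymethyl)-3-methyl-3-(4-methyl-2-oxopent-3-enyl)cyclohexan-1-one
Conditions: aq. HF (48 %), MeCN, 0 °C → rt
Reagents that add atoms: none
Why: acidic fluoride desilylation frees the primary alcohol without the basic conditions that would cause retro-aldol cleavage or early enolate chemistry.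

**Step 9**
Reactants: 14 (3R)-2-(hydroxymethyl)-3-methyl-3-(4-methyl-2-oxopent-3-enyl)cyclohexan-1-one
Product: 16 (R)-3-methyl-2-methylidene-3-(4-methyl-2-oxopent-3-enyl)cyclohexan-1-one, via primary mesylate 15 (not isolated)
Conditions: MeSO2Cl, Et3N (4 equiv), CH2Cl2, −10 °C → rt
Reagents that add atoms: none
Why: mesylation followed by E1cB elimination of the β-mesyloxy ketone gives the exocyclic enone from both C5 epimers; Et3N is too weak to form the extended dienolate, so the precursor should be isolable, and the neighbouring quaternary carbon suppresses its dimerisation.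

**Step 10**
Reactants: 16 (R)-3-methyl-2-methylidene-3-(4-methyl-2-oxopent-3-enyl)cyclohexan-1-one
Product: 19 5αH-7β-isopropenyl-10β-methyl-trans-decalin-4,8-dione, via extended potassium dienolate 17 (not isolated), via potassium C4 enolate 18 (not isolated)
Conditions: KOtBu (0.2 equiv), THF–tBuOH (10:1), 0.02 M, −20 → 0 °C; AcOH quench at −20 °C
Reagents that add atoms: none
Why: tBuOK removes a γ-proton (C12/C13) of the s-cis isobutenyl ketone to give the (Z)-extended dienolate 17, whose α-carbon C7 adds to the unsubstituted terminus C6 of the exocyclic enone, forming C6–C7 and the C4 enolate 18, which tBuOH protonates at C5 while returning the alkoxide, so the base is catalytic. The closest known reaction types are the intramolecular Michael addition of ketone enolates to α-methylene ketones and the deconjugative α-alkylation of dienolates of β,β-dimethyl enones. Ring B (C5–C6–C7–C8–C9–C10) closes 6-endo-trig at the acceptor, with the donor C7=C8 enolate bond inside the new ring, through a chair carrying the C10 methyl axial. C5 is set by protonation of 18 on the α face, anti to the adjacent axial C10 methyl, giving the trans fusion that should also be preferred at equilibrium because both carbons 1,3 to that methyl (C4 and C8) are trigonal; C7 is set by reversible enolisation, which leaves the isopropenyl group equatorial (β). The step needs α- over γ-attack of the dienolate and C–C bond formation at C6 only: attack through C12 would need an eight-membered ring, the cross-conjugated C9 enolate could only close a cyclobutane, and aldol additions of C7 or C3 to the other carbonyl give strained bridged ketols that revert. Any product that drifts into conjugation (7(11)-ene) converges in step 11 through the same dienolate.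

**Step 11**
Reactants: 19 5αH-7β-isopropenyl-10β-methyl-trans-decalin-4,8-dione
Product: 21 7α-hydroxy-7β-isopropenyl-10β-methyl-5αH-trans-decalin-4,8-dione, via potassium dienolate 20 (not isolated)
Conditions: KOtBu (1.15 equiv), THF, −40 °C; then (±)-trans-2-(phenylsulfonyl)-3-phenyloxaziridine, −78 → −40 °C; NH4Cl (aq) at −78 °C
Reagents that add atoms: 2-(phenylsulfonyl)-3-phenyloxaziridine, O=S(=O)(c1ccccc1)N1OC1c1ccccc1
Why: under equilibrating conditions the most acidic C–H (C7–H, α to C8 and allylic) gives the extended dienolate 20, which takes oxygen from the N-sulfonyloxaziridine at its α-carbon (Davis enolate hydroxylation); delivery along the axial direction on the α face, anti to the C10 methyl, makes the hydroxyl axial (7α) and keeps the isopropenyl group equatorial.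

**Step 12**
Reactants: 21 7α-hydroxy-7β-isopropenyl-10β-methyl-5αH-trans-decalin-4,8-dione
Product: 22 7β-isopropenyl-10β-methyl-7α-(triethylsilyloxy)-5αH-trans-decalin-4,8-dione
Conditions: Et3SiOTf, 2,6-lutidine, CH2Cl2, −78 → 0 °C
Reagents that add atoms: triethylsilyl triflate, CC[Si](CC)(CC)OS(=O)(=O)C(F)(F)F
Why: silyl triflate with 2,6-lutidine silylates the hindered tertiary α-ketol at low temperature without enol-silylating the ketones, and the ether blocks alkoxide formation and α-ketol rearrangement in the base step that follows.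

**Step 13**
Reactants: 22 7β-isopropenyl-10β-methyl-7α-(triethylsilyloxy)-5αH-trans-decalin-4,8-dione
Product: 24 7β-isopropenyl-10β-methyl-8-oxo-7α-(triethylsilyloxy)-5αH-octalin-3-en-4-yl triflate (C3=C4 enol triflate), via lithium C3–C4 enolate 23 (not isolated)
Conditions: LiN(iPr)2 (1.05 equiv), THF, −78 °C (ketone added to base); then N-(5-chloropyridin-2-yl)triflimide, −78 °C
Reagents that add atoms: N-(5-chloropyridin-2-yl)bis(trifluoromethanesulfonyl)imide, O=S(=O)(N(c1ccc(Cl)cn1)S(=O)(=O)C(F)(F)F)C(F)(F)F
Why: kinetic deprotonation should remove the unhindered axial C3–H of the C4 ketone in preference to the tertiary C5–H and to the neopentyl C9–H2 of the C8 ketone, which is flanked by fully substituted C7 and shielded on its α face by the axial silyloxy group; O-triflation at −78 °C (enol triflate formation) fixes the C3=C4 regiochemistry and ends the epimerisability of C5.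

**Step 14**
Reactants: 24 C3=C4 enol triflate
Product: 25 7α-(triethylsilyloxy)-5αH-eudesma-3,11-dien-8-one
Conditions: MeZnCl, Pd(PPh3)4 (5 mol %), THF, 25–50 °C
Reagents that add atoms: methylzinc chloride, C[Zn]Cl
Why: Negishi cross-coupling of the alkenyl triflate installs C15 on C4 with retention of the alkene position, and the organozinc does not add to the hindered C8 ketone.

**Step 15**
Reactants: 25 7α-(triethylsilyloxy)-5αH-eudesma-3,11-dien-8-one
Product: 28 4β-acetoxy-3β-hydroxy-7α-(triethylsilyloxy)-5αH-eudesm-11-en-8-one, via 3α-iodo-4β-acetate 26 (not isolated), via β-face acetoxonium ion 27 (not isolated)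
Conditions: I2 (1.05 equiv), AgOAc (2.3 equiv), AcOH, 20 °C, dark; then H2O–AcOH, 60 °C
Reagents that add atoms: silver acetate, CC(=O)[O-].[Ag+]; water, O
Why: Woodward cis-hydroxylation: iodonium forms on the open α face of the electron-rich trisubstituted C3=C4 alkene (the isopropenyl group is neopentyl and inductively deactivated by the adjacent silyloxy and keto groups), acetate opens it trans-diaxially at tertiary C4 to give 26, silver-assisted displacement of the axial C3 iodide by the anti 4β-acetate gives the acetoxonium ion 27, and water opens 27 with the usual preference for the axial ester, so both oxygens end β (cis to the C10 methyl) with the acetate on the tertiary axial C4 oxygen and the equatorial C3 hydroxyl free.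

**Step 16**
Reactants: 28 4β-acetoxy-3β-hydroxy-7α-(triethylsilyloxy)-5αH-eudesm-11-en-8-one; 29 angelic acid ((Z)-2-methylbut-2-enoic acid)
Product: 31 4β-acetoxy-3β-angeloyloxy-7α-(triethylsilyloxy)-5αH-eudesm-11-en-8-one, via angelic 2,4,6-trichlorobenzoic anhydride 30 (not isolated)
Conditions: 29, 2,4,6-Cl3C6H2COCl, Et3N, toluene, 20 °C; then 28, toluene, 80 °C
Reagents that add atoms: none
Why: mixed-anhydride (Yamaguchi-type) esterification without a nucleophilic catalyst acylates the only free hydroxyl, the equatorial secondary C3–OH, at the less hindered angeloyl carbonyl and is the established way to keep the (Z) geometry of angelates, which acid chloride or DMAP methods tend to isomerise to tiglates.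

**Step 17**
Reactants: 31 4β-acetoxy-3β-angeloyloxy-7α-(triethylsilyloxy)-5αH-eudesm-11-en-8-one
Product: 32 4β-acetoxy-3β-[(Z)-2-methylbut-2-enoyloxy]-7α-hydroxy-5αH-eudesm-11-en-8-one (CNP0381775.1)
Conditions: HF·pyridine, pyridine–THF, 0 °C → rt
Reagents that add atoms: none
Why: fluoride cleavage of the triethylsilyl ether under mildly acidic conditions frees the tertiary 7α-hydroxyl without ester cleavage, acyl migration, angelate isomerisation or α-ketol rearrangement; any material that lost the silyl group in step 15 is already the target at this point.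

**Compound list**

1 | 3-ethoxycyclohex-2-en-1-one | CCOC1=CC(=O)CCC1 | starting material
2 | allylmagnesium bromide | C=CC[Mg]Br | starting material
3 | 1-allyl-3-ethoxycyclohex-2-en-1-ol (racemic; not isolated) | C=CCC1(O)C=C(OCC)CCC1 | intermediate
4 | 3-allylcyclohex-2-en-1-one | C=CCC1=CC(=O)CCC1 | intermediate
5 | dimethylaluminium (R)-3-allyl-3-methylcyclohex-1-en-1-olate (not isolated) | C=CC[C@@]1(C)CCCC(O[Al](C)C)=C1 | intermediate
6 | (R)-3-allyl-3-methyl-1-(trimethylsilyloxy)cyclohex-1-ene | C=CC[C@@]1(C)CCCC(O[Si](C)(C)C)=C1 | intermediate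
7 | (3R)-3-allyl-2-(hydroxymethyl)-3-methylcyclohexan-1-one (both C2 epimers) | C=CC[C@@]1(C)CCCC(=O)C1CO | intermediate
8 | (3R)-3-allyl-2-[(tert-butyldimethylsilyloxy)methyl]-3-methylcyclohexan-1-one (both C2 epimers) | C=CC[C@@]1(C)CCCC(=O)C1CO[Si](C)(C)C(C)(C)C | intermediate
9 | secondary ozonide (3-substituted 1,2,4-trioxolane) of 8 (not isolated) | C1OC(OO1)C[C@@]2(C)CCCC(=O)C2CO[Si](C)(C)C(C)(C)C | intermediate
10 | 2-[(1R)-2-[(tert-butyldimethylsilyloxy)methyl]-1-methyl-3-oxocyclohexyl]acetaldehyde | O=CC[C@@]1(C)CCCC(=O)C1CO[Si](C)(C)C(C)(C)C | intermediate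
11 | 2-methylprop-1-enylmagnesium bromide | CC(C)=C[Mg]Br | starting material
12 | (3R)-2-[(tert-butyldimethylsilyloxy)methyl]-3-(2-hydroxy-4-methylpent-3-enyl)-3-methylcyclohexan-1-one (epimers at C2 and at the carbinol) | CC(C)=CC(O)C[C@@]1(C)CCCC(=O)C1CO[Si](C)(C)C(C)(C)C | intermediate
13 | (3R)-2-[(tert-butyldimethylsilyloxy)methyl]-3-methyl-3-(4-methyl-2-oxopent-3-enyl)cyclohexan-1-one | CC(C)=CC(=O)C[C@@]1(C)CCCC(=O)C1CO[Si](C)(C)C(C)(C)C | intermediate
14 | (3R)-2-(hydroxymethyl)-3-methyl-3-(4-methyl-2-oxopent-3-enyl)cyclohexan-1-one | CC(C)=CC(=O)C[C@@]1(C)CCCC(=O)C1CO | intermediate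
15 | methanesulfonate of 14 (not isolated) | CC(C)=CC(=O)C[C@@]1(C)CCCC(=O)C1COS(C)(=O)=O | intermediate
16 | (R)-3-methyl-2-methylidene-3-(4-methyl-2-oxopent-3-enyl)cyclohexan-1-one (key-step precursor) | CC(C)=CC(=O)C[C@@]1(C)CCCC(=O)C1=C | intermediate
17 | potassium (Z)-extended dienolate of 16 (C7=C8 and C11=C12; not isolated) | C=C(C)/C=C(\[O-])C[C@@]1(C)CCCC(=O)C1=C.[K+] | intermediate
18 | potassium C4(5)-enolate of the cyclised dione (not isolated) | C=C(C)[C@H]1CC2=C([O-])CCC[C@]2(C)CC1=O.[K+] | intermediate
19 | 5αH-7β-isopropenyl-10β-methyl-trans-decalin-4,8-dione (H-5 and H-7 α; isopropenyl equatorial) | C=C(C)[C@H]1C[C@@H]2[C@](C)(CCCC2=O)CC1=O | intermediate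
20 | potassium C7(8),C11(12)-dienolate of 19 (not isolated) | C=C(C)C1=C([O-])C[C@@]2(C)CCCC(=O)[C@@H]2C1.[K+] | intermediate
21 | 7α-hydroxy-7β-isopropenyl-10β-methyl-5αH-trans-decalin-4,8-dione (hydroxyl axial) | C=C(C)[C@@]1(O)C[C@@H]2[C@](C)(CCCC2=O)CC1=O | intermediate
22 | 7β-isopropenyl-10β-methyl-7α-(triethylsilyloxy)-5αH-trans-decalin-4,8-dione | C=C(C)[C@@]1(O[Si](CC)(CC)CC)C[C@@H]2[C@](C)(CCCC2=O)CC1=O | intermediate
23 | lithium C3(4)-enolate of 22 (not isolated) | C=C(C)[C@@]1(O[Si](CC)(CC)CC)C[C@@H]2[C@](C)(CCC=C2[O-])CC1=O.[Li+] | intermediate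
24 | C3=C4 enol triflate of 22 (triflyloxy on C4) | C=C(C)[C@@]1(O[Si](CC)(CC)CC)C[C@@H]2[C@](C)(CCC=C2OS(=O)(=O)C(F)(F)F)CC1=O | intermediate
25 | 7α-(triethylsilyloxy)-5αH-eudesma-3,11-dien-8-one | C=C(C)[C@@]1(O[Si](CC)(CC)CC)C[C@@H]2[C@](C)(CCC=C2C)CC1=O | intermediate
26 | 4β-acetoxy-3α-iodo-7α-(triethylsilyloxy)-5αH-eudesm-11-en-8-one (not isolated) | C=C(C)[C@@]1(O[Si](CC)(CC)CC)C[C@@H]2[C@](C)(CC[C@@H](I)[C@]2(C)OC(C)=O)CC1=O | intermediate
27 | 3β,4β-acetoxonium (2-methyl-1,3-dioxolan-2-ylium) acetate (not isolated) | C=C(C)[C@@]1(O[Si](CC)(CC)CC)C[C@@H]2[C@](C)(CC[C@@H]3OC(C)=[O+][C@]23C)CC1=O.CC(=O)[O-] | intermediate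
28 | 4β-acetoxy-3β-hydroxy-7α-(triethylsilyloxy)-5αH-eudesm-11-en-8-one | C=C(C)[C@@]1(O[Si](CC)(CC)CC)C[C@@H]2[C@](C)(CC[C@H](O)[C@]2(C)OC(C)=O)CC1=O | intermediate
29 | angelic acid, (Z)-2-methylbut-2-enoic acid | C/C=C(/C)C(=O)O | starting material
30 | angelic 2,4,6-trichlorobenzoic anhydride (not isolated) | C/C=C(/C)C(=O)OC(=O)c1c(Cl)cc(Cl)cc1Cl | intermediate
31 | 4β-acetoxy-3β-angeloyloxy-7α-(triethylsilyloxy)-5αH-eudesm-11-en-8-one | C=C(C)[C@@]1(O[Si](CC)(CC)CC)C[C@@H]2[C@](C)(CC[C@H](OC(=O)/C(C)=C\C)[C@]2(C)OC(C)=O)CC1=O | intermediate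
32 | 4β-acetoxy-3β-angeloyloxy-7α-hydroxy-5αH-eudesm-11-en-8-one (CNP0381775.1) | C=C(C)[C@@]1(O)C[C@@H]2[C@](C)(CC[C@H](OC(=O)/C(C)=C\C)[C@]2(C)OC(C)=O)CC1=O | target

**Step count**

Total step count: 17. Longest linear sequence: 17 steps (1 → 32); angelic acid enters at step 16.

**Steps most likely to fail**

Step 10 (key step). What may go wrong: γ-deprotonation may be slow enough that the exocyclic enone is consumed by intermolecular Michael addition or alkoxide addition; prolonged base may also erode the trans fusion at C5. Fallback: use the deconjugated isomer of the donor, whose C7 methylene is flanked by the ketone and the alkene and therefore gives the same dienolate by simple α-deprotonation with a weak amine base. Setting out from aldehyde 10, allylboration with 2-methylallylboronic acid pinacol ester (aldehyde-selective) should give the homoallylic alcohol F1. Dess–Martin oxidation then gives the β,γ-unsaturated ketone F2, and aq. HF in MeCN gives the hydroxy ketone F3. Mesylation with MeSO2Cl/Et3N passes through the mesylate F4 to the exocyclic enone F5, which on treatment with DBU in MeCN at 0 °C should cyclise through dienolate 17 and rejoin the route at 19. Isomerisation of F3 or F5 into conjugation merely returns 14 or 16.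

Step 15 (Woodward reaction). What may go wrong: iodonium formation may compete at the isopropenyl alkene; acetate may attack from the wrong face or at C3; and the acetyl group may migrate from the tertiary to the secondary oxygen during the warm aqueous stage. Fallback: replace the iodine electrophile by a peracid, which distinguishes the two alkenes more reliably, and reach the same acetoxonium ion by sulfonate solvolysis at lower temperature. Setting out from 25, mCPBA/NaHCO3 in CH2Cl2 at 0 °C should give the 3α,4α-epoxide F6 (attack anti to the C10 methyl). Acetic acid opens it trans-diaxially at tertiary C4 to the 3α-hydroxy-4β-acetate F7. MeSO2Cl/Et3N gives the axial 3α-mesylate F8, and solvolysis in moist AcOH/KOAc at 40–60 °C lets the anti 4β-acetate displace the mesylate (Winstein neighbouring-group participation) to give 27, which water opens to rejoin the route at 28.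

Step 11 (C7 hydroxylation). What may go wrong: deprotonation may compete at C3 or C9; oxygen may be transferred to the γ-carbon C12 or with poor facial selectivity; and the enolate may add to the sulfonimine by-product. Fallback: avoid enolate oxidation and bring in the oxygen by epoxidation of the conjugated isomer. Setting out from 19, DBU in warm toluene should move the alkene into conjugation to give the isopropylidene ketone F9. Weitz–Scheffer epoxidation (H2O2, NaOH, MeOH, 0 °C) gives the 7α,11-epoxide F10, the C7–O bond forming axially, anti to the C10 methyl. Me3SiOTf/DBU isomerises the epoxide to the allylic silyl ether (C11–O cleavage, loss of a methyl proton) to give the 7α-trimethylsilyloxy ketone F11. Aqueous citric acid then removes the silyl group (and any C4 silyl enol ether) to rejoin the route at 21.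

**Further compounds**

F1 | step 10 | (3R)-2-[(tert-butyldimethylsilyloxy)methyl]-3-(2-hydroxy-4-methylpent-4-enyl)-3-methylcyclohexan-1-one | C=C(C)CC(O)C[C@@]1(C)CCCC(=O)C1CO[Si](C)(C)C(C)(C)C
F2 | step 10 | (3R)-2-[(tert-butyldimethylsilyloxy)methyl]-3-methyl-3-(4-methyl-2-oxopent-4-enyl)cyclohexan-1-one | C=C(C)CC(=O)C[C@@]1(C)CCCC(=O)C1CO[Si](C)(C)C(C)(C)C
F3 | step 10 | (3R)-2-(hydroxymethyl)-3-methyl-3-(4-methyl-2-oxopent-4-enyl)cyclohexan-1-one | C=C(C)CC(=O)C[C@@]1(C)CCCC(=O)C1CO
F4 | step 10 | methanesulfonate of F3 (not isolated) | C=C(C)CC(=O)C[C@@]1(C)CCCC(=O)C1COS(C)(=O)=O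
F5 | step 10 | (R)-3-methyl-2-methylidene-3-(4-methyl-2-oxopent-4-enyl)cyclohexan-1-one | C=C(C)CC(=O)C[C@@]1(C)CCCC(=O)C1=C
F6 | step 15 | 3α,4α-epoxy-7α-(triethylsilyloxy)-5αH-eudesm-11-en-8-one | C=C(C)[C@@]1(O[Si](CC)(CC)CC)C[C@@H]2[C@](C)(CC[C@H]3O[C@@]23C)CC1=O
F7 | step 15 | 4β-acetoxy-3α-hydroxy-7α-(triethylsilyloxy)-5αH-eudesm-11-en-8-one | C=C(C)[C@@]1(O[Si](CC)(CC)CC)C[C@@H]2[C@](C)(CC[C@@H](O)[C@]2(C)OC(C)=O)CC1=O
F8 | step 15 | 4β-acetoxy-3α-(methanesulfonyloxy)-7α-(triethylsilyloxy)-5αH-eudesm-11-en-8-one | C=C(C)[C@@]1(O[Si](CC)(CC)CC)C[C@@H]2[C@](C)(CC[C@@H](OS(C)(=O)=O)[C@]2(C)OC(C)=O)CC1=O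
F9 | step 11 | 10β-methyl-7-(propan-2-ylidene)-5αH-trans-decalin-4,8-dione | CC(C)=C1C[C@@H]2[C@](C)(CCCC2=O)CC1=O
F10 | step 11 | 7α,11-epoxide of F9 (spiro-oxirane, oxygen α on C7) | CC1(C)O[C@@]12C[C@@H]3[C@](C)(CCCC3=O)CC2=O
F11 | step 11 | 7β-isopropenyl-10β-methyl-7α-(trimethylsilyloxy)-5αH-trans-decalin-4,8-dione | C=C(C)[C@@]1(O[Si](C)(C)C)C[C@@H]2[C@](C)(CCCC2=O)CC1=O
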